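A closed, stirred vessel at one temperature takes X and J to E, J also goes over to L, and E can leave the solution as the solid Z.

| flask | X | J | remark | time |
|---|---|---|---|---|
| Friday's | 0.025 M | 5 equiv | run made earlier |  |
| Wednesday's | 0.10 M | 5 equiv | run made earlier |  |
| flask | 0.050 M | 5.00 equiv |  | 15 d |

| run | time / d | X / % | E / % |
|---|---|---|---|
| Friday's | 1.67 | 29.4 | 69.9 |
| Friday's | 5.00 | 11.1 | 88.8 |
| Friday's | 8.00 | 10.6 | 89.3 |
| Friday's | 12.0 | 10.2 | 88.3 |
| Friday's | 20.0 | 10.8 | 89.3 |
| Wednesday's | 4.00 | 0.6 | 99.2 |
| Wednesday's | 8.00 | 1.4 | 98.5 |
| Wednesday's | 10.0 | 1.6 | 99.4 |
| Wednesday's | 15.0 | 0.3 | 98.7 |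
| Wednesday's | 20.0 | 1.6 | 99.5 |

(readings scatter by 0.5 percentage points)

1. why nothing more happens at 15 d, or that something still does (all of X has reacted / J has run out first / it is still moving / forward and back rates have come level)
2. part of the X gone at 15 d
3. the E standing at 15 d, as a percentage of the X charged

- what is said of E includes Z
- Z is a solid; its amount is given per volume of the solution
- the numbers in the tables scatter with a standard deviation of 0.5 percentage points
- reactions considered so far: X + J <-> E; J <-> L; Z <-> E
- the reaction counts as stopped when no species that holds the X changes by six tenths of a point or more over the second half of the time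

Turn the time first. Friday's X is flat from 5.00 d and Wednesday's from 4.00 d, so you expect the 15 d of this flask to add nothing: a balance, with X left over.

The equivalents stay at 5.00 equiv, as in both runs, so they change nothing between them.

The X charge is the setting that moves. Let x be the fraction of X left and n the equivalents; J with L then stands at n − 1 + x on the same scale. At balance with Z standing, dissolved E is held and J keeps its ratio to L, so the concentrations of X and of J with L keep one product, in effect a solubility product. The saturation number q = x(n − 1 + x) therefore goes with the inverse square of the charge.

Friday's flat readings average x = 10.7%, so q = 0.438. Carried to Wednesday's charge, this q gives x = 0.685%, while a solution without solid gives about 3.07%. Wednesday's readings average 1.10%, nearer the first figure than the second. So you assume Z in both runs, which these readings do not prove, and carry Friday's q.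

For this flask q becomes 0.110. Write x = q/(n − 1 + x): the first round, with x dropped on the right, gives x = 2.74%, and putting that back gives 2.72%.

The forecast says forward and back rates have come level, with 95.6% of the X gone and 95.6% standing as E, below your 97.3%, on this ground: “The flask, at intermediate concentration, should therefore be at equilibrium by 15 d, with X left over and no loss of mass.”

In the flask forward and back rates have come level, with 97.4% of the X gone and 97.4% as E.

    X + J ⇌ E (K = 7.20 L mol⁻¹, k = 0.00570 L mol⁻¹ min⁻¹)
    J ⇌ L (K = 0.0650, k = 0.00930 min⁻¹)
    Z ⇌ E, rate k3*(cs3 - [E]) while solid is left; crystals form when [E] > cs3 (solubility = 1.80 mM, k = 0.150 min⁻¹)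

At 15.0 d this flask leaves x = 2.6%, which makes q = 0.107, with 93.8% of the X charged standing as Z. Now take q to the neighbouring flask, charged with 0.013 M of X at the same equivalents. The squared charge ratio raises q to 1.58. The rounds run 39.4%, then 35.9%, then 36.1%. The neighbouring flask stands at 36.2% of X, with 50.0% as Z.

Readings and results are calculated for substances that don't exist; scatter was added.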